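**Strategy.** The plan rests on disconnecting the C2–C8 bond of the cyclobutane (eucarvone locants; C8 is the diazoacetate carbon), the ring that spans C2 and C7 of the seven-membered ring. In step 6, epoxidation of C2=C3 in a 1-siloxybicyclo[5.1.0]oct-2-ene-8-carboxylate makes the ester-bearing cyclopropane carbon C8 shift from C1 to C2; one operation gives the four-membered ring, the quaternary C2(CH3) centre, the C3 carbinol and the C1 ketone. The feature exploited is that C2(CH3) is a cyclobutane carbon flanked by the oxygenated C3 and by the cyclobutane carbon C1 that carries the enone carbonyl. The precursor is eucarvone's ring with C2=C3, a C5 silyl ether and a siloxycyclopropane ester fused at C1–C7.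

Key step: step 6

Remark (locants): C1–C7 are the ring carbons of eucarvone (C1 carbonyl carbon, C2 the C(CH3) carbon, C6 the C(CH3)2 carbon); C8 is the carbon from methyl diazoacetate, C9 the methoxymethylene carbon on C1, C10 the former ester carbon on C8, C11 the methylene carbon added to C10.

Remark (assumption on facial control): a rhodium carbenoid should approach C7 on the face away from the pseudoaxial C6 methyl, i.e. anti to a pseudoequatorial C5 silyl ether, whereas the target has O5 and C8 on the same face; C5 is therefore carried as the (S)-epimer, serving only to relay absolute configuration to C1, C7 and C8, and is re-set in steps 12 and 14 (which also differentiates the two esters).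

Remark (assumption on absolute sense): the sense of the asymmetric epoxidation is assigned by analogy with 2,2-dimethyl-2H-chromene; should it, or the facial sense of step 5, prove opposite, the antipodal catalyst in step 1 leads to the same target because C5 is re-set.

Step 1
Reactants: 1 eucarvone
Product: 2 (4S,5R)-4,5-epoxy-2,6,6-trimethylcyclohept-2-en-1-one
Conditions: (S,S)-[N,N′-bis(3,5-di-tert-butylsalicylidene)-1,2-cyclohexanediaminato]MnCl (5 mol%), mCPBA, NMO, CH2Cl2, −78 °C
Reagents that add atoms: mCPBA (3-chloroperoxybenzoic acid), O=C(OO)c1cccc(Cl)c1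
Why: Jacobsen–Katsuki epoxidation: the cis-disubstituted C4=C5 bond, conjugated on one side and next to the quaternary C6 on the other (the 2,2-dimethylchromene pattern), is the only electron-rich alkene, the enone C2=C3 bond being deactivated, and the chiral (salen)Mn oxo species sets C4 and C5 together.

Step 2
Reactants: 2 (4S,5R)-epoxy enone
Product: 4 (S)-5-hydroxy-2,6,6-trimethylcyclohept-2-en-1-one, via deconjugated hydroxy enone 3 (not isolated)
Conditions: SmI2 (2.2 equiv), MeOH, THF, −78 °C; work-up; then DBU (0.2 equiv), CH2Cl2, rt
Reagents that add atoms: none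
Why: SmI2 reduction of a γ,δ-epoxy enone cleaves only the allylic C4–O bond, so the C5–O stereocentre is retained, and the kinetically α-protonated β,γ-enone is returned to conjugation by base-catalysed isomerisation.

Step 3
Reactants: 4 (S)-hydroxy enone
Product: 5 (S)-2,6,6-trimethyl-5-(triethylsilyloxy)cyclohept-2-en-1-one
Conditions: Et3SiCl, imidazole, DMAP (cat.), DMF, rt
Reagents that add atoms: chlorotriethylsilane, CC[Si](Cl)(CC)CC
Why: Standard silylation of a secondary alcohol; the triethylsilyl group withstands the basic steps yet is later removed by dilute acid beside a tert-butyldimethylsilyl ether.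

Step 4
Reactants: 5 triethylsilyl ether enone
Product: 6 triethyl{[(1S)-2,2,5-trimethyl-4-(trimethylsilyloxy)cyclohepta-3,5-dien-1-yl]oxy}silane
Conditions: LiN(iPr)2, THF, −78 °C; Me3SiCl, Et3N, −78 → 0 °C; non-aqueous work-up
Reagents that add atoms: chlorotrimethylsilane, C[Si](C)(C)Cl
Why: Kinetic α′-deprotonation of the enone at C7 (as with isophorone, a methylene next to a quaternary carbon) and O-silylation give the cross-conjugated 2-siloxy-1,3-diene, and no stereocentre is formed.

Step 5
Reactants: 6 silyl dienol ether; 7 methyl diazoacetate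
Product: 8 methyl (1R,5S,7R,8S)-2,6,6-trimethyl-5-(triethylsilyloxy)-1-(trimethylsilyloxy)bicyclo[5.1.0]oct-2-ene-8-carboxylate
Conditions: Rh2(OAc)4 (1 mol%), slow addition of 7 (2 equiv), CH2Cl2, rt
Reagents that add atoms: none
Why: Rh-carbenoid cyclopropanation of a silyl enol ether: the electrophilic carbenoid attacks C7 of the electron-rich C1=C7 bond (charge developing at C1 is stabilised by oxygen, unlike attack on C2=C3) from the face away from the pseudoaxial C6 methyl, which is the face anti to the pseudoequatorial C5 silyl ether and sets C1 and C7, while the ester takes the exo position and sets C8.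

Step 6
Reactants: 8 siloxycyclopropane ester
Product: 10 methyl (1S,2R,4S,6R,8S)-2-hydroxy-1,5,5-trimethyl-7-oxo-4-(triethylsilyloxy)bicyclo[4.1.1]octane-8-carboxylate, via siloxycyclopropyl oxirane 9 (not isolated)
Conditions: mCPBA (1.05 equiv), NaHCO3 (solid), CH2Cl2, −20 → 0 °C; aqueous work-up
Reagents that add atoms: mCPBA (3-chloroperoxybenzoic acid), O=C(OO)c1cccc(Cl)c1
Why: The peracid epoxidises C2=C3 to give oxirane 9; as its tertiary C2–O bond ionises, the C1–C8 bond, polarised towards C8 by the siloxy donor on C1 and the ester on C8, shifts to C2 and C1 becomes a silyl oxocarbenium ion that loses silicon to leave the ketone. The closest known reaction type is the epoxidation-triggered semipinacol ring expansion of 1-siloxy-1-vinylcyclopropanes to 2-(1-hydroxyalkyl)cyclobutanones. The one ring closed, the cyclobutanone C1–C2–C8–C7, forms by enlargement of the three-membered ring through this 1,2-shift (C8 opens the oxirane at C2 from the rear), and it bridges C2 and C7 of the seven-membered ring. C3 is fixed by the face of epoxidation and C2 by the antiperiplanar migration with inversion, so both are controlled by C8, i.e. by the cis-fused cyclopropane made in step 5, while C7 and C8 are carried through unchanged. The step needs epoxidation anti to C8 and migration of C8 rather than of the ring carbon C7: C8 stands almost perpendicular over one alkene face while the C1 siloxy group on the other is splayed outwards, and in the anti epoxide the exocyclic C1–C8 bond lies close to antiperiplanar to C2–O whereas the ring bond C1–C7 is held gauche to it. One equivalent of peracid at low temperature over solid NaHCO3 limits acid-induced opening of the donor–acceptor cyclopropane and Baeyer–Villiger oxidation of the product.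

Step 7
Reactants: 10 hydroxy cyclobutanone ester
Product: 11 tert-butyldimethylsilyl ether of 10 at O3
Conditions: tBuMe2SiOTf, 2,6-lutidine, CH2Cl2, −78 → 0 °C
Reagents that add atoms: tert-butyldimethylsilyl triflate, CC(C)(C)[Si](C)(C)OS(=O)(=O)C(F)(F)F
Why: Silylation of a hindered secondary alcohol with a silyl triflate and a weak hindered base, conditions under which the β-hydroxy cyclobutanone cannot undergo retro-aldol cleavage.

Step 8
Reactants: 11 silyl-protected cyclobutanone ester
Product: 12 methoxymethylene derivative of 11 at C1
Conditions: Ph3PCH2OMe Cl, KN(SiMe3)2, THF, 0 °C → rt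
Reagents that add atoms: (methoxymethyl)triphenylphosphonium chloride, COC[P+](c1ccccc1)(c1ccccc1)c1ccccc1.[Cl-]
Why: Wittig methoxymethylenation of the strained cyclobutanone, which cannot enolise (C2 is quaternary and C7 a bridgehead), adds C9 as a masked aldehyde while the hindered ester is left alone; the enol ether geometry is irrelevant.

Step 9
Reactants: 12 enol ether ester
Product: 13 bis(enol ether) with a 1-methoxyvinyl group on C8
Conditions: Cp2TiMe2 (3 equiv), toluene, 70 °C, dark
Reagents that add atoms: dimethyltitanocene Cp2TiMe2, C[Ti](C)(C1C=CC=C1)C1C=CC=C1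
Why: Petasis methylenation converts the methyl ester into a 1-methoxyvinyl group (a masked methyl ketone, adding C11) in a molecule that no longer contains a ketone; silyl ethers and the first enol ether are inert.

Step 10
Reactants: 13 bis(enol ether)
Product: 15 tricyclic enone with free 5-hydroxyl, via keto aldehyde 14 (not isolated)
Conditions: HCl (0.5 M aq.), THF, 0 °C → rt; work-up; then KOH, MeOH, rt
Reagents that add atoms: water, O
Why: Acid hydrolysis unmasks the C9 aldehyde and the C10 methyl ketone and removes the triethylsilyl ether but not the more hindered, more stable TBS ether, and base then epimerises the enolisable C1 and C8 centres and effects the intramolecular aldol condensation of C11 onto C9, which can close the six-membered ring only when both carbonyl arms lie on the cyclobutane face remote from the four-carbon bridge and thereby fixes C1.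

Step 11
Reactants: 15 tricyclic enone
Product: 16 tertiary allylic alcohol
Conditions: MeLi (3 equiv), THF, −78 °C; H2O quench
Reagents that add atoms: methyllithium, [Li]C
Why: 1,2-Addition of an organolithium to an enone that cannot enolise (its α′ and γ hydrogens sit on bridgehead carbons), one equivalent being spent on the free hydroxyl; the new carbinol centre is erased in the next step.

Step 12
Reactants: 16 allylic alcohol diol
Product: 17 enedione
Conditions: pyridinium chlorochromate [C5H5NH][CrO3Cl] (4 equiv), 4 Å molecular sieves, CH2Cl2, rt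
Reagents that add atoms: pyridinium chlorochromate, [O-][Cr](=O)(=O)Cl.c1cc[nH+]cc1
Why: Babler–Dauben oxidative 1,3-transposition: the tertiary allylic chromate ester rearranges suprafacially to C9 and is oxidised to the β-methyl enone (the apoverbenone-to-verbenone pattern), and the same reagent oxidises the free C5 alcohol to the ketone.

Step 13
Reactants: 17 enedione silyl ether
Product: 18 β-hydroxy ketone
Conditions: HF·pyridine, THF, 0 °C → rt
Reagents that add atoms: none
Why: Fluoride-mediated desilylation under acidic, non-basic conditions, so that the β-oxygenated ketone neither eliminates nor undergoes retro-aldol cleavage.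

Step 14
Reactants: 18 β-hydroxy ketone
Product: 19 hydroxy isobutyrate
Conditions: iPrCHO (6 equiv), SmI2 (0.3 equiv, premixed with the aldehyde), THF, −10 °C
Reagents that add atoms: isobutyraldehyde, CC(C)C=O
Why: Evans–Tishchenko reduction: the samarium-bound hemiacetal formed from the C3 hydroxyl and the aldehyde transfers hydride through a six-membered transition state to the face of the C5 ketone on the side of O3, so the new hydroxyl is anti to O3 (sets C5), O3 leaves as the isobutyrate, and the enone carbonyl, which has no β-hydroxyl, is untouched.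

Step 15
Reactants: 19 hydroxy isobutyrate
Product: 20 CNP0214356.1
Conditions: methacryloyl chloride, Et3N, DMAP (cat.), CH2Cl2, 0 °C → rt
Reagents that add atoms: methacryloyl chloride, C=C(C)C(Cl)=O
Why: DMAP-catalysed acylation of the remaining secondary alcohol with an acid chloride; no stereocentre is affected and the isobutyrate on the opposite face is not expected to migrate.

**Compound list**

1 | eucarvone (2,6,6-trimethylcyclohepta-2,4-dien-1-one) | CC1=CC=CC(C)(C)CC1=O | starting material
2 | (4S,5R)-4,5-epoxy-2,6,6-trimethylcyclohept-2-en-1-one (cis-oxirane on the former C4=C5 bond) | CC1=C[C@@H]2O[C@@H]2C(C)(C)CC1=O | intermediate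
3 | (5S)-5-hydroxy-2,6,6-trimethylcyclohept-3-en-1-one (C2 epimers, not isolated) | CC1C=C[C@H](O)C(C)(C)CC1=O | intermediate
4 | (S)-5-hydroxy-2,6,6-trimethylcyclohept-2-en-1-one | CC1=CC[C@H](O)C(C)(C)CC1=O | intermediate
5 | (S)-2,6,6-trimethyl-5-(triethylsilyloxy)cyclohept-2-en-1-one | CC[Si](CC)(CC)O[C@H]1CC=C(C)C(=O)CC1(C)C | intermediate
6 | triethyl{[(1S)-2,2,5-trimethyl-4-(trimethylsilyloxy)cyclohepta-3,5-dien-1-yl]oxy}silane | CC[Si](CC)(CC)O[C@H]1CC=C(C)C(O[Si](C)(C)C)=CC1(C)C | intermediate
7 | methyl diazoacetate | COC(=O)C=[N+]=[N-] | starting material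
8 | methyl (1R,5S,7R,8S)-2,6,6-trimethyl-5-(triethylsilyloxy)-1-(trimethylsilyloxy)bicyclo[5.1.0]oct-2-ene-8-carboxylate (ester exo; C8 anti to O5) | CC[Si](CC)(CC)O[C@H]1CC=C(C)[C@]2(O[Si](C)(C)C)[C@@H](C(=O)OC)[C@@H]2C1(C)C | intermediate
9 | 2,3-epoxide of 8, oxirane oxygen anti to C8 (not isolated) | CC[Si](CC)(CC)O[C@H]1C[C@H]3O[C@@]3(C)[C@]2(O[Si](C)(C)C)[C@@H](C(=O)OC)[C@@H]2C1(C)C | intermediate
10 | methyl (1S,2R,4S,6R,8S)-2-hydroxy-1,5,5-trimethyl-7-oxo-4-(triethylsilyloxy)bicyclo[4.1.1]octane-8-carboxylate | CC[Si](CC)(CC)O[C@H]1C[C@@H](O)[C@@]2(C)C(=O)[C@H]([C@@H]2C(=O)OC)C1(C)C | intermediate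
11 | 10 with the 2-hydroxyl (O3) as tert-butyldimethylsilyl ether | CC[Si](CC)(CC)O[C@H]1C[C@@H](O[Si](C)(C)C(C)(C)C)[C@@]2(C)C(=O)[C@H]([C@@H]2C(=O)OC)C1(C)C | intermediate
12 | 11 with the ketone replaced by a methoxymethylene group (E/Z mixture, inconsequential) | CC[Si](CC)(CC)O[C@H]1C[C@@H](O[Si](C)(C)C(C)(C)C)[C@@]2(C)C(=COC)[C@H]([C@@H]2C(=O)OC)C1(C)C | intermediate
13 | 12 with the ester replaced by a 1-methoxyvinyl group | CC[Si](CC)(CC)O[C@H]1C[C@@H](O[Si](C)(C)C(C)(C)C)[C@@]2(C)C(=COC)[C@H]([C@@H]2C(=C)OC)C1(C)C | intermediate
14 | keto aldehyde: formyl on C1, acetyl on C8, free 5-OH, 3-OTBS (C1 epimers, not isolated) | O[C@H]1C[C@@H](O[Si](C)(C)C(C)(C)C)[C@@]2(C)C(C=O)[C@H]([C@@H]2C(C)=O)C1(C)C | intermediate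
15 | tricyclic enone: C8–C10(=O)–C11H=C9H–C1 ring closed across the cyclobutane; 3-OTBS; (5S)-OH | O[C@H]1C[C@@H](O[Si](C)(C)C(C)(C)C)[C@@]2(C)[C@@H]3C=CC(=O)[C@H]2[C@@H]3C1(C)C | intermediate
16 | tertiary allylic alcohol from methyl addition at C10 (carbinol drawn for attack anti to the C2 methyl; inconsequential) | O[C@H]1C[C@@H](O[Si](C)(C)C(C)(C)C)[C@@]2(C)[C@@H]3C=C[C@](C)(O)[C@H]2[C@@H]3C1(C)C | intermediate
17 | enedione: C9 ketone, C11=C10(CH3) alkene, C5 ketone, 3-OTBS | O=C1C[C@@H](O[Si](C)(C)C(C)(C)C)[C@@]2(C)[C@@H]3C(=O)C=C(C)[C@H]2[C@@H]3C1(C)C | intermediate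
18 | β-hydroxy ketone: 17 with free 3-OH | O=C1C[C@@H](O)[C@@]2(C)[C@@H]3C(=O)C=C(C)[C@H]2[C@@H]3C1(C)C | intermediate
19 | 3-O-isobutyrate with free (5R)-hydroxyl anti to O3 | O[C@@H]1C[C@@H](OC(=O)C(C)C)[C@@]2(C)[C@@H]3C(=O)C=C(C)[C@H]2[C@@H]3C1(C)C | intermediate
20 | CNP0214356.1: 6-(isobutyryloxy)-3,3,7,11-tetramethyl-9-oxotricyclo[5.4.0.0^2,8]undec-10-en-4-yl methacrylate, configuration as in the SMILES | C=C(C)C(=O)O[C@@H]1C[C@@H](OC(=O)C(C)C)[C@@]2(C)[C@@H]3C(=O)C=C(C)[C@H]2[C@@H]3C1(C)C | target

Total step count: 15. Longest linear sequence: 15 steps (1 → 20); methyl diazoacetate 7 enters in step 5.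

**Steps most likely to fail**

1. Step 6. What may go wrong: acid-induced heterolysis of the polarised C1–C8 bond, opening the donor–acceptor cyclopropane to the γ-keto ester before the shift. Epoxidation on the C8 face would allow only migration of C7 (ring contraction), and the cyclobutanone may be over-oxidised. Fallback (removal of the acceptor before the ring expansion, so that an ordinary 1-siloxy-1-vinylcyclopropane is used): starting from 8, iBu2AlH in CH2Cl2 at −78 °C reduces the ester to the cyclopropylmethanol F1, and Ac2O/pyridine gives its acetate F2. Buffered mCPBA then forms the oxirane F3, which should rearrange in the flask to the acetoxymethyl hydroxy cyclobutanone F4. tBuMe2SiOTf/2,6-lutidine gives the silyl ether F5, K2CO3 in MeOH frees the primary alcohol F6, and TEMPO with PhI(OAc)2 in wet MeCN oxidises it to the carboxylic acid F7. Me3SiCHN2 in MeOH/toluene esterifies F7 and the route is rejoined at 11.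

2. Step 5. What may go wrong: carbenoid addition to the C2=C3 bond, weak facial discrimination by the remote C5 ether, or carbene dimerisation outpacing attack at the hindered C7. Fallback (stereocontrol moved from the substrate to the catalyst): starting from 6, cyclopropanation with 7 is run with CuOTf and the matched enantiomer of 2,2′-isopropylidenebis(4-tert-butyl-2-oxazoline), a catalyst type known for face-selective cyclopropanation of silyl enol ethers with diazoacetates. The route is rejoined at 8, and this fallback makes no new compound (entry F0).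

3. Step 14. What may go wrong: no hydride transfer to the hindered α-quaternary C5 ketone, single-electron reduction of the enone by SmI2, or acyl migration between O3 and O5. Fallback (reduction and acylation separated): starting from 18, Me4NBH(OAc)3 in AcOH/MeCN at −20 °C (Saksena–Evans hydroxyl-directed reduction, inert to the enone) should give the anti-diol F8. Isobutyric anhydride with DMAP at low temperature should then acylate the less encumbered O3, whose neighbour is the tied-back bridgehead C2, in preference to O5, whose neighbour is the gem-dimethyl carbon. The route is rejoined at 19; this site selectivity is the weak point of the fallback.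

**Further compounds**

F1 | step 6 | 8 with the ester reduced to hydroxymethyl | CC[Si](CC)(CC)O[C@H]1CC=C(C)[C@]2(O[Si](C)(C)C)[C@@H](CO)[C@@H]2C1(C)C
F2 | step 6 | acetate of F1 | CC[Si](CC)(CC)O[C@H]1CC=C(C)[C@]2(O[Si](C)(C)C)[C@@H](COC(C)=O)[C@@H]2C1(C)C
F3 | step 6 | 2,3-epoxide of F2, oxirane oxygen anti to C8 (not isolated) | CC[Si](CC)(CC)O[C@H]1C[C@H]3O[C@@]3(C)[C@]2(O[Si](C)(C)C)[C@@H](COC(C)=O)[C@@H]2C1(C)C
F4 | step 6 | analogue of 10 with acetoxymethyl in place of the ester | CC[Si](CC)(CC)O[C@H]1C[C@@H](O)[C@@]2(C)C(=O)[C@H]([C@@H]2COC(C)=O)C1(C)C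
F5 | step 6 | tert-butyldimethylsilyl ether of F4 at O3 | CC[Si](CC)(CC)O[C@H]1C[C@@H](O[Si](C)(C)C(C)(C)C)[C@@]2(C)C(=O)[C@H]([C@@H]2COC(C)=O)C1(C)C
F6 | step 6 | analogue of 11 with hydroxymethyl in place of the ester | CC[Si](CC)(CC)O[C@H]1C[C@@H](O[Si](C)(C)C(C)(C)C)[C@@]2(C)C(=O)[C@H]([C@@H]2CO)C1(C)C
F7 | step 6 | carboxylic acid corresponding to 11 | CC[Si](CC)(CC)O[C@H]1C[C@@H](O[Si](C)(C)C(C)(C)C)[C@@]2(C)C(=O)[C@H]([C@@H]2C(=O)O)C1(C)C
F0 | step 5 | none | none
F8 | step 14 | anti-3,5-diol: 18 with the C5 ketone reduced, O5 anti to O3 | O[C@@H]1C[C@@H](O)[C@@]2(C)[C@@H]3C(=O)C=C(C)[C@H]2[C@@H]3C1(C)C
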